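Tripling the partner gives the dawn run 3.33 times the target of the autumn run at 1.8 s, and tripling the starting material gives the dusk run 3.31 times. Autumn's reading there carries a scatter of 8.57% of its value, so I take each order as one. The flask is closed and stirred, and starting material and partner make target.

| setting | autumn | summer | dusk | dawn | midnight |
|---|---|---|---|---|---|
| starting material | 0.200 M | 0.120 M | 0.600 M | 0.200 M | 0.200 M |
| partner | 0.600 M | 0.520 M | 0.600 M | 1.80 M | 0.600 M |
| time |  |  |  |  | 140 s |

- autumn run (time / s: [target] / M): 1.8: 0.0070; 3.5: 0.0149; 6.7: 0.0249; 13: 0.0422; 24: 0.0599; 46: 0.0750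
- summer run (time / s: [target] / M): 1.8: 0.0033; 3.5: 0.0073; 6.7: 0.0136; 13: 0.0230; 24: 0.0339; 46: 0.0421
- dusk run (time / s: [target] / M): 1.8: 0.0232; 3.5: 0.0423; 6.7: 0.0732; 13: 0.1189; 24: 0.1650; 46: 0.1989
- dawn run (time / s: [target] / M): 1.8: 0.0233; 3.5: 0.0403; 6.7: 0.0650; 13: 0.0925; 24: 0.1085; 46: 0.0957

(standard deviation of a reading: 6 × 10⁻⁴ M)

- Overall: starting material + partner -> target.
- Constant volume, constant temperature.
- "The second partner" is partner.
- An order is taken over about fifteen percent of the charge, up and down.

1. the exponent of [starting material] in the starting rate at the charge of the autumn run (at the point where two percent of the starting material have become target) (one fixed amount of target, the same in the runs compared)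
2. the exponent of [partner] in the starting rate at the charge of the autumn run (at the point where two percent of the starting material have become target)
3. target in the midnight run at 140 s, as a share of the starting material charged

I read the last two rows of these tables as fractions of the charge. From 24 s to 46 s, autumn rises from 29.9% to 37.5%, summer from 28.3% to 35.1%, and dusk from 27.5% to 33.1%. Dawn falls from 54.2% to 47.8%, so I read the loss there.

I write the share as a height, times a falling exponential in a constant b, times one minus an exponential in a constant c. Height times c is the starting slope, which I read as 0.0647 s⁻¹.

Ignoring the rise, dawn's last two rows give 0.00571 s⁻¹. That implies a height of 62.2% and c of 0.104 s⁻¹. Putting this rise back gives 0.00923 s⁻¹. A second round gives a height of 73.8%, c of 0.0877 s⁻¹ and 0.0108 s⁻¹. The correction is shrinking, so I stop. This 0.0108 s⁻¹ is my tail constant, the fraction of the standing target lost per second once the rise has faded.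

The midnight flask has autumn's charge. If the tail is pseudo-first-order in partner, its constant is 0.00360 s⁻¹. Autumn's slope at 3.5 s is 0.0213 s⁻¹, which puts its rise term at 89.1% complete at 46 s. Carrying the tail to 140 s, I commit to 30.0%.

The forecast gives orders of 1 and 1 and a share of 20%, lower than mine, with the words “This is an extrapolation, so the range is wide”.

The flask gives orders of 1.0 and 1.0 and a share of 27.3%, which is 2.7 percentage points below my share.

    starting material + partner ⇌ target (0.03810 M⁻¹ s⁻¹, 0.006110 s⁻¹)
    target + partner → side product (0.007570 M⁻¹ s⁻¹)
    starting material → decomposed substrate (0.01420 s⁻¹)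

At the midnight charge, starting material enters the forward step at 0.0229 s⁻¹, faster than it turns to decomposed substrate at 0.0142 s⁻¹. While target stands, it passes to side product at 0.00454 s⁻¹ at the charged partner and returns to starting material at 0.00611 s⁻¹. Autumn's reading and 27.3% give a tail constant of 0.00462 s⁻¹, higher than my 0.00360 s⁻¹. The dawn run's tail, read at 0.0108 s⁻¹, is 2.34 times that for 3.00 times the partner.

The data are simulated for an exercise; the scatter is artificial.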